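**Retrosynthetic overview**
1. Ring A (C1 CH2-arm, C2 OH, C3 aroyl, C4 OH, C5 alkenyl, C6 OMe) is an acylphloroglucinol: oxygen on C2, C4 and C6 alternates with carbon on C1, C3 and C5, so it is read as a folded tetraketide chain started by the 3-hydroxybenzoyl group. Ring A is the only ring formed; ring B is bought as methyl 3-hydroxybenzoate.
2. Late disconnections on the finished ring: the C5–alkenyl bond (Suzuki coupling of a C5 iodide), the C6 O–Me bond (methylation of the one phenol not chelated to the ketone) and the silyl ether on ring B.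
3. Key disconnection C2–C3: Claisen ring closure of an open-chain methyl 2-alkyl-3,5,7-trioxo-7-arylheptanoate with Mg(OMe)2. The arm sits on the carbon next to the ester, so the competing aldol closure cannot give an arene.
4. The chain is grown from a C12 methyl ester by two acetylations (ester enolate, then β-keto ester dianion) and one aroylation (trianion).
5. The C12 ester comes from (R)-limonene by cleavage of the ring C1=C2 alkene, methylenation of the C1 ketone and Arndt–Eistert homologation of the C2 acid. Limonene C4 becomes the (R) centre of the arm, limonene C3 the arm CH2, limonene C2 ring carbon C2, and the diazomethane carbon ring carbon C1.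

Key step: step 11

Remark: the β-keto ester, diketo ester and triketo ester intermediates are mixtures of epimers at the carbon between ester and ketone and of keto–enol tautomers. This has no consequence, because that carbon becomes aromatic C1. Limonene oxide is used as its cis/trans mixture. The ring-A numbering of the overview is used throughout.

**Route**

Step 1
Reactants: 1 (R)-(+)-limonene [(4R)-1-methyl-4-(prop-1-en-2-yl)cyclohex-1-ene]
Product: 2 (4R)-1-methyl-4-(prop-1-en-2-yl)-7-oxabicyclo[4.1.0]heptane (limonene 1,2-oxide, cis/trans mixture at the epoxide)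
Conditions: mCPBA (1.0 equiv), CH2Cl2, 0 °C
Reagents that add atoms: mCPBA (3-chloroperoxybenzoic acid), O=C(OO)c1cccc(Cl)c1
Why: Prilezhaev epoxidation, in which the trisubstituted ring alkene is more electron-rich than the 1,1-disubstituted isopropenyl group and should react selectively with one equivalent of peracid, the epoxide configuration being irrelevant because both epoxide carbons become carbonyl carbons and C4 is untouched.

Step 2
Reactants: 2 (4R)-limonene 1,2-oxide
Product: 4 (3R)-6-oxo-3-(prop-1-en-2-yl)heptanal, via diol 3 (not isolated)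
Conditions: H5IO6 (1.2 equiv), THF/H2O, 0 → 25 °C
Reagents that add atoms: water, O
Why: Acid-mediated epoxide hydrolysis to the diol followed by Malaprade glycol cleavage with the same periodic acid should open the ring between the two oxygenated carbons without touching the isopropenyl group or the stereocentre, which lies β to the new aldehyde.

Step 3
Reactants: 4 (3R)-6-oxo-3-(prop-1-en-2-yl)heptanal
Product: 5 (3R)-6-oxo-3-(prop-1-en-2-yl)heptanoic acid
Conditions: NaClO2, NaH2PO4, 2-methyl-2-butene (excess), t-BuOH/H2O, 0 → 25 °C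
Reagents that add atoms: sodium chlorite, [Na+].[O-]Cl=O
Why: Pinnick oxidation converts only the aldehyde into the acid under buffered conditions, the methyl ketone being inert and the isopropenyl group being shielded from HOCl by the alkene scavenger.

Step 4
Reactants: 5 (3R)-6-oxo-3-(prop-1-en-2-yl)heptanoic acid
Product: 6 (3R)-6-methyl-3-(prop-1-en-2-yl)hept-6-enoic acid
Conditions: Ph3PCH3Br (3.0 equiv), KOtBu (3.0 equiv), THF, 0 → 50 °C; mild acidic work-up
Reagents that add atoms: methyltriphenylphosphonium bromide, C[P+](c1ccccc1)(c1ccccc1)c1ccccc1.[Br-]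
Why: Wittig methylenation, in which the acid is carried as its unreactive potassium carboxylate (hence the excess ylide) so that only the methyl ketone becomes the second 1,1-disubstituted alkene, the stereocentre lying α to neither carbonyl group.

Step 5
Reactants: 6 (3R)-6-methyl-3-(prop-1-en-2-yl)hept-6-enoic acid
Product: 8 (4R)-1-diazo-7-methyl-4-(prop-1-en-2-yl)oct-7-en-2-one, via mixed anhydride 7 (not isolated)
Conditions: i-BuOCOCl, Et3N, THF, −15 °C; then CH2N2, Et2O, −15 → 0 °C
Reagents that add atoms: diazomethane, C=[N+]=[N-]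
Why: First half of the Arndt–Eistert homologation, the acid being activated as a mixed carbonic anhydride under basic conditions (no HCl that could add to the alkenes) and then C-acylating diazomethane.

Step 6
Reactants: 8 (4R)-1-diazo-7-methyl-4-(prop-1-en-2-yl)oct-7-en-2-one
Product: 10 methyl (4R)-7-methyl-4-(prop-1-en-2-yl)oct-7-enoate, via ketene 9 (not isolated)
Conditions: PhCO2Ag (10 mol%), Et3N, MeOH, 25 °C, dark
Reagents that add atoms: methanol, CO
Why: Silver-catalysed Wolff rearrangement (loss of N2, 1,2-shift of the alkyl CH2 group, which is not the stereocentre) gives a ketene that methanol traps as the homologated methyl ester, and the alkenes should not react because no copper or rhodium carbenoid is involved.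

Step 7
Reactants: 10 methyl (4R)-7-methyl-4-(prop-1-en-2-yl)oct-7-enoate; 11 N-methoxy-N-methylacetamide
Product: 13 methyl 2-[(2R)-5-methyl-2-(prop-1-en-2-yl)hex-5-en-1-yl]-3-oxobutanoate, via lithium enolate 12 (not isolated)
Conditions: LiN(iPr)2 (1.1 equiv), THF, −78 °C; then 11, −78 → −20 °C; AcOH quench
Reagents that add atoms: none
Why: Crossed Claisen acylation of a lithium ester enolate with a Weinreb amide, whose chelated tetrahedral adduct does not collapse before the quench, so the acidic β-keto ester is never released in the presence of enolate and neither double acylation nor proton transfer should intervene; the new centre is a labile epimer mixture that later becomes aromatic C1.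

Step 8
Reactants: 13 methyl 2-[(2R)-5-methyl-2-(prop-1-en-2-yl)hex-5-en-1-yl]-3-oxobutanoate; 11 N-methoxy-N-methylacetamide
Product: 15 methyl 2-[(2R)-5-methyl-2-(prop-1-en-2-yl)hex-5-en-1-yl]-3,5-dioxohexanoate, via dilithium dienolate 14 (not isolated)
Conditions: LiN(iPr)2 (2.2 equiv), THF, −78 → 0 °C; then 11, 0 °C; AcOH quench
Reagents that add atoms: none
Why: γ-Acylation of a β-keto ester dianion, which reacts at its more basic terminal carbon (the future ring carbon C5) with the Weinreb amide, again stopping at the tetrahedral stage, to give the 3,5-diketo ester.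

Step 9
Reactants: 16 methyl 3-hydroxybenzoate
Product: 17 methyl 3-[tri(propan-2-yl)silyloxy]benzoate
Conditions: TIPSCl, imidazole, DMF, 25 °C
Reagents that add atoms: chlorotri(propan-2-yl)silane (TIPSCl), CC(C)[Si](Cl)(C(C)C)C(C)C
Why: Standard imidazole-mediated silylation of a phenol, the bulky TIPS ether being chosen because it has to survive lithium amide, magnesium methoxide, carbonate and aqueous phosphate before fluoride removes it at the end.

Step 10
Reactants: 15 methyl 2-[(2R)-5-methyl-2-(prop-1-en-2-yl)hex-5-en-1-yl]-3,5-dioxohexanoate; 17 methyl 3-[tri(propan-2-yl)silyloxy]benzoate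
Product: 19 methyl 2-[(2R)-5-methyl-2-(prop-1-en-2-yl)hex-5-en-1-yl]-3,5,7-trioxo-7-{3-[tri(propan-2-yl)silyloxy]phenyl}heptanoate, via trilithium trienolate 18 (not isolated)
Conditions: LiN(iPr)2 (4.2 equiv), THF, −78 → 0 °C; then 17 (1.2 equiv), 0 °C; AcOH quench at −78 °C; crude product used directly
Reagents that add atoms: none
Why: Polyanion Claisen acylation, in which the terminal carbanion of the trienolate (the future ring carbon C3) is the most basic site and attacks the non-enolisable aromatic ester, the fourth equivalent of amide base absorbing the proton of the more acidic tetracarbonyl product.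

Step 11
Reactants: 19 methyl 2-[(2R)-5-methyl-2-(prop-1-en-2-yl)hex-5-en-1-yl]-3,5,7-trioxo-7-{3-[tri(propan-2-yl)silyloxy]phenyl}heptanoate
Product: 21 {2,4,6-trihydroxy-3-[(2R)-5-methyl-2-(prop-1-en-2-yl)hex-5-en-1-yl]phenyl}{3-[tri(propan-2-yl)silyloxy]phenyl}methanone, via cyclohexanetrione 20 (not isolated)
Conditions: Mg(OMe)2 (6 equiv), MeOH, 25 → 50 °C; cold 0.5 M HCl work-up
Reagents that add atoms: none
Why: Mg(OMe)2 turns the polycarbonyl chain into magnesium enolates whose chelate rings fold it, the doubly activated carbon C3 (between the C4 ketone and the aroyl carbonyl) adds to the ester carbonyl C2, methoxide leaves, and the 2-aroylcyclohexane-1,3,5-trione 20 so formed enolises to the aromatic triol. The closest known reaction type is the base-mediated Claisen (Dieckmann) cyclisation of 3,5,7-triketo esters to acylphloroglucinols, the laboratory counterpart of polyketide folding, used here on a member of that class that carries an alkyl group next to the ester. Ring A closes in a 6-(enolexo)-exo-trig mode by formation of the C2–C3 bond. No stereocentre is formed: the epimeric carbon between ester and ketone becomes aromatic C1, and the limonene-derived centre is separated from every carbonyl by a CH2 group and cannot enolise. The step needs Claisen closure to beat the only other six-membered closure, aldol attack of C1 on the aroyl carbonyl, and the arm on C1 secures this, because that aldol would have to build a quaternary carbon next to a tertiary alkoxide, cannot lead to an arene and should revert, while the Claisen product leaves the equilibrium as a chelated magnesium phenoxide. Methanol as solvent makes ester exchange harmless, and the mild magnesium alkoxide at 50 °C or below should leave the aryl TIPS ether and the alkenes untouched.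

Step 12
Reactants: 21 {2,4,6-trihydroxy-3-[(2R)-5-methyl-2-(prop-1-en-2-yl)hex-5-en-1-yl]phenyl}{3-[tri(propan-2-yl)silyloxy]phenyl}methanone
Product: 22 {2,6-dihydroxy-4-methoxy-3-[(2R)-5-methyl-2-(prop-1-en-2-yl)hex-5-en-1-yl]phenyl}{3-[tri(propan-2-yl)silyloxy]phenyl}methanone (methyl ether at ring-A C6)
Conditions: Me2SO4 (1.05 equiv), K2CO3 (1.1 equiv), acetone, 0 → 25 °C
Reagents that add atoms: dimethyl sulfate, COS(=O)(=O)OC
Why: Williamson O-methylation, in which only the C6 hydroxyl (para to the ketone) is free of a hydrogen bond to the benzophenone carbonyl and is also the most acidic, so one equivalent of the hard electrophile with a weak base in an aprotic medium should methylate it selectively and disfavour C-methylation at C5.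

Step 13
Reactants: 22 {2,6-dihydroxy-4-methoxy-3-[(2R)-5-methyl-2-(prop-1-en-2-yl)hex-5-en-1-yl]phenyl}{3-[tri(propan-2-yl)silyloxy]phenyl}methanone
Product: 23 {2,6-dihydroxy-3-iodo-4-methoxy-5-[(2R)-5-methyl-2-(prop-1-en-2-yl)hex-5-en-1-yl]phenyl}{3-[tri(propan-2-yl)silyloxy]phenyl}methanone (iodine at ring-A C5)
Conditions: NIS (1.0 equiv), MeCN, −20 °C, dark
Reagents that add atoms: N-iodosuccinimide, O=C1CCC(=O)N1I
Why: Electrophilic aromatic iodination at C5, the only unsubstituted carbon of ring A and doubly activated by the flanking OH and OMe groups, while ring B is deactivated by the ketone and the two 1,1-disubstituted alkenes should be outrun by the phloroglucinol ring at low temperature with one equivalent of reagent.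

Step 14
Reactants: 23 the C5 iodide; 24 4,4,5,5-tetramethyl-2-[(1E)-3-methylbut-1-en-1-yl]-1,3,2-dioxaborolane
Product: 25 {2,6-dihydroxy-4-methoxy-3-[(1E)-3-methylbut-1-en-1-yl]-5-[(2R)-5-methyl-2-(prop-1-en-2-yl)hex-5-en-1-yl]phenyl}{3-[tri(propan-2-yl)silyloxy]phenyl}methanone
Conditions: Pd(OAc)2 (5 mol%), SPhos (10 mol%), K3PO4, THF/H2O, 50 °C
Reagents that add atoms: none
Why: Suzuki–Miyaura coupling, in which oxidative addition of the aryl iodide to zerovalent palladium formed in the flask, transmetalation of the alkenylboronate and reductive elimination keep the E geometry of 24, the bulky biaryl phosphine coping with the electron-rich, di-ortho-substituted iodide that bears free phenols.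

Step 15
Reactants: 25 the TIPS-protected coupling product
Product: 26 {2,6-dihydroxy-4-methoxy-3-[(1E)-3-methylbut-1-en-1-yl]-5-[(2R)-5-methyl-2-(prop-1-en-2-yl)hex-5-en-1-yl]phenyl}(3-hydroxyphenyl)methanone (CNP0208548.1)
Conditions: Bu4NF (1.2 equiv), AcOH (1.2 equiv), THF, 0 °C
Reagents that add atoms: none
Why: Fluoride-mediated cleavage of the aryl silyl ether, buffered with acetic acid so that the phenols are not exposed to strongly basic fluoride, should free the ring-B hydroxyl and leave the methyl ether, the three alkenes and the stereocentre untouched.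

**Compound list**
1 | (R)-(+)-limonene, (4R)-1-methyl-4-(prop-1-en-2-yl)cyclohex-1-ene | CC1=CC[C@@H](CC1)C(C)=C | starting material
2 | (4R)-1-methyl-4-(prop-1-en-2-yl)-7-oxabicyclo[4.1.0]heptane (cis/trans mixture) | CC12OC1C[C@@H](CC2)C(C)=C | intermediate
3 | (4R)-1-methyl-4-(prop-1-en-2-yl)cyclohexane-1,2-diol (formed in the flask) | CC1(O)C(O)C[C@@H](CC1)C(C)=C | intermediate
4 | (3R)-6-oxo-3-(prop-1-en-2-yl)heptanal | CC(=O)CC[C@H](CC=O)C(C)=C | intermediate
5 | (3R)-6-oxo-3-(prop-1-en-2-yl)heptanoic acid | CC(=O)CC[C@H](CC(=O)O)C(C)=C | intermediate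
6 | (3R)-6-methyl-3-(prop-1-en-2-yl)hept-6-enoic acid | C=C(C)CC[C@H](CC(=O)O)C(C)=C | intermediate
7 | (3R)-6-methyl-3-(prop-1-en-2-yl)hept-6-enoic 2-methylpropyl carbonic anhydride (formed in the flask) | C=C(C)CC[C@H](CC(=O)OC(=O)OCC(C)C)C(C)=C | intermediate
8 | (4R)-1-diazo-7-methyl-4-(prop-1-en-2-yl)oct-7-en-2-one | C=C(C)CC[C@H](CC(=O)C=[N+]=[N-])C(C)=C | intermediate
9 | (4R)-7-methyl-4-(prop-1-en-2-yl)octa-1,7-dien-1-one (ketene, formed in the flask) | C=C(C)CC[C@H](CC=C=O)C(C)=C | intermediate
10 | methyl (4R)-7-methyl-4-(prop-1-en-2-yl)oct-7-enoate | C=C(C)CC[C@H](CCC(=O)OC)C(C)=C | intermediate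
11 | N-methoxy-N-methylacetamide | CC(=O)N(C)OC | starting material
12 | lithium (4R)-1-methoxy-7-methyl-4-(prop-1-en-2-yl)octa-1,7-dien-1-olate (enolate of 10, formed in the flask) | [Li+].C=C(C)CC[C@H](CC=C([O-])OC)C(C)=C | intermediate
13 | methyl 2-[(2R)-5-methyl-2-(prop-1-en-2-yl)hex-5-en-1-yl]-3-oxobutanoate (epimers at C2) | COC(=O)C(C[C@@H](CCC(C)=C)C(C)=C)C(C)=O | intermediate
14 | dilithium 1-methoxy-2-[(2R)-5-methyl-2-(prop-1-en-2-yl)hex-5-en-1-yl]buta-1,3-diene-1,3-bis(olate) (dienolate of 13, formed in the flask) | [Li+].[Li+].COC([O-])=C(C[C@@H](CCC(C)=C)C(C)=C)C([O-])=C | intermediate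
15 | methyl 2-[(2R)-5-methyl-2-(prop-1-en-2-yl)hex-5-en-1-yl]-3,5-dioxohexanoate | COC(=O)C(C[C@@H](CCC(C)=C)C(C)=C)C(=O)CC(C)=O | intermediate
16 | methyl 3-hydroxybenzoate | COC(=O)c1cccc(O)c1 | starting material
17 | methyl 3-[tri(propan-2-yl)silyloxy]benzoate | COC(=O)c1cccc(O[Si](C(C)C)(C(C)C)C(C)C)c1 | intermediate
18 | trilithium 1-methoxy-2-[(2R)-5-methyl-2-(prop-1-en-2-yl)hex-5-en-1-yl]hexa-1,3,5-triene-1,3,5-tris(olate) (trienolate of 15, formed in the flask) | [Li+].[Li+].[Li+].COC([O-])=C(C[C@@H](CCC(C)=C)C(C)=C)C([O-])=CC([O-])=C | intermediate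
19 | methyl 2-[(2R)-5-methyl-2-(prop-1-en-2-yl)hex-5-en-1-yl]-3,5,7-trioxo-7-{3-[tri(propan-2-yl)silyloxy]phenyl}heptanoate | COC(=O)C(C[C@@H](CCC(C)=C)C(C)=C)C(=O)CC(=O)CC(=O)c1cccc(O[Si](C(C)C)(C(C)C)C(C)C)c1 | intermediate
20 | 4-[(2R)-5-methyl-2-(prop-1-en-2-yl)hex-5-en-1-yl]-2-{3-[tri(propan-2-yl)silyloxy]benzoyl}cyclohexane-1,3,5-trione (formed in the flask as its magnesium enolate) | C=C(C)CC[C@H](CC1C(=O)CC(=O)C(C(=O)c2cccc(O[Si](C(C)C)(C(C)C)C(C)C)c2)C1=O)C(=C)C | intermediate
21 | {2,4,6-trihydroxy-3-[(2R)-5-methyl-2-(prop-1-en-2-yl)hex-5-en-1-yl]phenyl}{3-[tri(propan-2-yl)silyloxy]phenyl}methanone | C=C(C)CC[C@H](Cc1c(O)cc(O)c(C(=O)c2cccc(O[Si](C(C)C)(C(C)C)C(C)C)c2)c1O)C(=C)C | intermediate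
22 | {2,6-dihydroxy-4-methoxy-3-[(2R)-5-methyl-2-(prop-1-en-2-yl)hex-5-en-1-yl]phenyl}{3-[tri(propan-2-yl)silyloxy]phenyl}methanone | C=C(C)CC[C@H](Cc1c(OC)cc(O)c(C(=O)c2cccc(O[Si](C(C)C)(C(C)C)C(C)C)c2)c1O)C(=C)C | intermediate
23 | {2,6-dihydroxy-3-iodo-4-methoxy-5-[(2R)-5-methyl-2-(prop-1-en-2-yl)hex-5-en-1-yl]phenyl}{3-[tri(propan-2-yl)silyloxy]phenyl}methanone | C=C(C)CC[C@H](Cc1c(OC)c(I)c(O)c(C(=O)c2cccc(O[Si](C(C)C)(C(C)C)C(C)C)c2)c1O)C(=C)C | intermediate
24 | 4,4,5,5-tetramethyl-2-[(1E)-3-methylbut-1-en-1-yl]-1,3,2-dioxaborolane | CC(C)/C=C/B1OC(C)(C)C(C)(C)O1 | starting material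
25 | {2,6-dihydroxy-4-methoxy-3-[(1E)-3-methylbut-1-en-1-yl]-5-[(2R)-5-methyl-2-(prop-1-en-2-yl)hex-5-en-1-yl]phenyl}{3-[tri(propan-2-yl)silyloxy]phenyl}methanone | C=C(C)CC[C@H](Cc1c(OC)c(/C=C/C(C)C)c(O)c(C(=O)c2cccc(O[Si](C(C)C)(C(C)C)C(C)C)c2)c1O)C(=C)C | intermediate
26 | {2,6-dihydroxy-4-methoxy-3-[(1E)-3-methylbut-1-en-1-yl]-5-[(2R)-5-methyl-2-(prop-1-en-2-yl)hex-5-en-1-yl]phenyl}(3-hydroxyphenyl)methanone | C=C(C)CC[C@H](Cc1c(O)c(C(=O)c2cccc(O)c2)c(O)c(/C=C/C(C)C)c1OC)C(=C)C | target

**Step count**
Total step count: 15.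
Longest linear sequence: 14 steps (steps 1–8 and 10–15, from 1 to 26); step 9 is a one-step side branch.

**Steps most likely to fail**

Step 11 (key step). What may go wrong: the carbanion at C1 adds to the aroyl carbonyl faster than C3 adds to the hindered, α-branched ester, and the aldol adduct dehydrates towards C3 to a non-aromatic cyclohexenedione; or methoxide cleaves the chain by retro-Claisen fragmentation before it closes. Fallback: a pyrone relay that removes C1 as a nucleophile before the ring is closed. It sets out from 15 and comes back to the route at 22, so that steps 10 to 12 are replaced. Heating 15 with DBU in toluene should lactonise it (enol oxygen of the 5-oxo group onto the ester) to 4-hydroxy-6-methyl-3-[(2R)-5-methyl-2-(prop-1-en-2-yl)hex-5-en-1-yl]-2H-pyran-2-one F1. Dimethyl sulfate and K2CO3 in acetone should then give 4-methoxy-6-methyl-3-[(2R)-5-methyl-2-(prop-1-en-2-yl)hex-5-en-1-yl]-2H-pyran-2-one F2, in which the future C6 methoxyl is already fixed. LiN(iPr)2 deprotonates the 6-methyl group, and the anion (two equivalents) is acylated by 17 to give 4-methoxy-3-[(2R)-5-methyl-2-(prop-1-en-2-yl)hex-5-en-1-yl]-6-(2-oxo-2-{3-[tri(propan-2-yl)silyloxy]phenyl}ethyl)-2H-pyran-2-one F3. Mg(OMe)2 in methanol should open the lactone to an (E)-β-methoxy enoate in which C1 is an sp2 carbon and can no longer act as an aldol donor, and the C3 carbanion closes onto the ester as in step 11 to give 22 directly.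

Step 10. What may go wrong: the third deprotonation is slow next to the branched centre, so that partly deprotonated material condenses with itself, and proton transfer from the more acidic acylation product quenches the trienolate before the rather unreactive ester is consumed. Fallback: aldol addition and oxidation in place of acylation. It sets out from 15 and 17 and comes back at 19. Reduction of 17 with iBu2AlH in CH2Cl2 at −78 °C should give 3-[tri(propan-2-yl)silyloxy]benzaldehyde F4. The trienolate of 15 (LiN(iPr)2, 3.2 equiv) adds through its terminal carbon to F4 at −78 °C, where no acidic product is formed, to give methyl 7-hydroxy-2-[(2R)-5-methyl-2-(prop-1-en-2-yl)hex-5-en-1-yl]-3,5-dioxo-7-{3-[tri(propan-2-yl)silyloxy]phenyl}heptanoate F5. Dess–Martin periodinane (NaHCO3-buffered, CH2Cl2) then oxidises the benzylic alcohol of F5 to the ketone, which is 19.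

Step 13. What may go wrong: the iodonium donor is intercepted by the isopropenyl group of the arm with participation of the neighbouring C2 hydroxyl (iodoetherification to a chroman) or by the terminal alkene, or a second iodination follows the first. Fallback: the C5 side chain is brought in through an aldehyde, with no electrophilic halogen. It sets out from 22 and comes back at 25, so that steps 13 and 14 are replaced. ortho-Formylation of 22 with paraformaldehyde, MgCl2 and Et3N in MeCN (the magnesium phenoxide of the C4 hydroxyl delivers formaldehyde to C5) should give 2,4-dihydroxy-6-methoxy-5-[(2R)-5-methyl-2-(prop-1-en-2-yl)hex-5-en-1-yl]-3-{3-[tri(propan-2-yl)silyloxy]benzoyl}benzaldehyde F6. Wittig olefination of F6 with the ylide from commercial isobutyltriphenylphosphonium bromide and KN(SiMe3)2 (excess, the two phenols being carried as phenoxides) should give 25 together with its Z isomer, {2,6-dihydroxy-4-methoxy-3-[(1Z)-3-methylbut-1-en-1-yl]-5-[(2R)-5-methyl-2-(prop-1-en-2-yl)hex-5-en-1-yl]phenyl}{3-[tri(propan-2-yl)silyloxy]phenyl}methanone F7. The mixture is equilibrated to the E alkene 25 with catalytic PhSSPh under irradiation (reversible thiyl radical addition).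

**Further compounds**
F1 | step 11 | 4-hydroxy-6-methyl-3-[(2R)-5-methyl-2-(prop-1-en-2-yl)hex-5-en-1-yl]-2H-pyran-2-one | CC1=CC(O)=C(C[C@@H](CCC(C)=C)C(C)=C)C(=O)O1
F2 | step 11 | 4-methoxy-6-methyl-3-[(2R)-5-methyl-2-(prop-1-en-2-yl)hex-5-en-1-yl]-2H-pyran-2-one | CC1=CC(OC)=C(C[C@@H](CCC(C)=C)C(C)=C)C(=O)O1
F3 | step 11 | 4-methoxy-3-[(2R)-5-methyl-2-(prop-1-en-2-yl)hex-5-en-1-yl]-6-(2-oxo-2-{3-[tri(propan-2-yl)silyloxy]phenyl}ethyl)-2H-pyran-2-one | O=C(CC1=CC(OC)=C(C[C@@H](CCC(C)=C)C(C)=C)C(=O)O1)c1cccc(O[Si](C(C)C)(C(C)C)C(C)C)c1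
F4 | step 10 | 3-[tri(propan-2-yl)silyloxy]benzaldehyde | O=Cc1cccc(O[Si](C(C)C)(C(C)C)C(C)C)c1
F5 | step 10 | methyl 7-hydroxy-2-[(2R)-5-methyl-2-(prop-1-en-2-yl)hex-5-en-1-yl]-3,5-dioxo-7-{3-[tri(propan-2-yl)silyloxy]phenyl}heptanoate | COC(=O)C(C[C@@H](CCC(C)=C)C(C)=C)C(=O)CC(=O)CC(O)c1cccc(O[Si](C(C)C)(C(C)C)C(C)C)c1
F6 | step 13 | 2,4-dihydroxy-6-methoxy-5-[(2R)-5-methyl-2-(prop-1-en-2-yl)hex-5-en-1-yl]-3-{3-[tri(propan-2-yl)silyloxy]benzoyl}benzaldehyde | C=C(C)CC[C@H](Cc1c(OC)c(C=O)c(O)c(C(=O)c2cccc(O[Si](C(C)C)(C(C)C)C(C)C)c2)c1O)C(=C)C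
F7 | step 13 | {2,6-dihydroxy-4-methoxy-3-[(1Z)-3-methylbut-1-en-1-yl]-5-[(2R)-5-methyl-2-(prop-1-en-2-yl)hex-5-en-1-yl]phenyl}{3-[tri(propan-2-yl)silyloxy]phenyl}methanone | C=C(C)CC[C@H](Cc1c(OC)c(/C=C\C(C)C)c(O)c(C(=O)c2cccc(O[Si](C(C)C)(C(C)C)C(C)C)c2)c1O)C(=C)C
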